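After 3.00 min the east run holds 90.7% of its starting material and the south-west run 90.4%, a gap of 0.3 percentage points at a scatter of 0.5 points, although the second substrate stood at 1.40 and 2.20 times the starting material.

common to all: starting material 0.40 M; free catalyst 14 mM
- east: second substrate 0.56 M; partner 0.60 M; run made earlier
- south-west: second substrate 0.88 M; partner 0.60 M; run made earlier
- alder: second substrate 0.400 M; partner 0.600 M; time 3.0 min
- elm: second substrate 0.400 M; partner 0.600 M; time 4.0 min

- east (time / min: target / %, catalyst intermediate A / %, starting material / %): 0.250: 0.4, 0.8, 98.0; 0.417: 1.2, 1.0, 97.9; 0.667: 3.6, 0.8, 97.2; 1.00: 3.2, 0.8, 95.8; 2.00: 7.1, 0.4, 92.8; 3.00: 8.9, 1.6, 90.7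
- south-west (time / min: target / %, catalyst intermediate A / %, starting material / %): 0.500: 1.7, 1.2, 97.3; 1.00: 3.3, 0.2, 95.4; 1.50: 5.6, 0, 94.6; 2.00: 6.4, 0, 94.2; 2.50: 7.6, 0, 92.2; 3.00: 8.7, 1.1, 90.4

(scatter of a reading: 0.5 percentage points)

- target is meant together with its idle complex
- reactions considered so far: free catalyst + target <-> idle complex; second substrate + free catalyst <-> catalyst intermediate B; starting material + free catalyst <-> catalyst intermediate A; partner + catalyst intermediate B -> free catalyst + second product; partner + catalyst intermediate A -> free catalyst + target

- which of these there is most of at the end, counted by the starting material in it, alder (starting material / target / catalyst intermediate A)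
- which of these there is most of at the end, counted by the starting material in it, elm (starting material / target / catalyst intermediate A)
- amount of the one of these that there is most of at the end, in percent of the starting material charged, alder
- amount of the one of these that there is most of at the end, in percent of the starting material charged, elm

Averaging the two runs gives 0.0315 min⁻¹; we call this the pace, the fraction of the charged starting material lost per minute. The gap gives no measure of the second substrate, so we make no allowance for its charge in alder and elm, 1.00 times the starting material. Held steady, the pace leaves 90.5% of the starting material in alder and 87.4% in elm. So we expect starting material to stay ahead of everything made from it,  even if all the loss were target.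

The forecast names starting material for alder and starting material for elm, at 90.3% and 88%, beside our own figures: “Starting material remains the largest by far in both.”

The flasks give starting material at 89.5% in alder and starting material at 86.9% in elm, with target at 9.97% and 12.6%.

    free catalyst + target ⇌ idle complex, settled at all times (K = 3.76 L mol⁻¹)
    second substrate + free catalyst ⇌ catalyst intermediate B (K = 1.10 L mol⁻¹, k = 0.202 L mol⁻¹ s⁻¹)
    starting material + free catalyst ⇌ catalyst intermediate A (K = 0.832 L mol⁻¹, k = 0.235 L mol⁻¹ s⁻¹)
    partner + catalyst intermediate B → free catalyst + second product (k = 1.09 L mol⁻¹ s⁻¹)
    partner + catalyst intermediate A → free catalyst + target (k = 0.181 L mol⁻¹ s⁻¹)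

In alder, starting material went to catalyst intermediate A while 77% of the partner still remained at the end, half of that step's turnover was done by 1.28 min, and free catalyst, the resting state, stood at the end at 68.3% of the catalyst charged; alder's pace from its start was 0.0351 min⁻¹ against the carried 0.0315 min⁻¹. Elm's pace from its start was 0.0328 min⁻¹ with 72% of its partner remaining, and alder's mixture read at 8.0 min had a lower one from its start, 0.0265 min⁻¹.

(The numbers in the tables stem from a simulated flask for an exercise.)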